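Numbering used here: C1 = exocyclic CH2 on C2; ring A (11-membered) = C2–C3(OAc)–C4–C5–C6(Me)–C7–C8–C9=C10(Me)–C11–C12; ring B (cyclohexene) = C9, C10, C11, C15(Me), C16(OH), C17(OH); ring C (cyclopentane) = C11, C12, C13, C14, C15.
Cuts (retro): C17 carbinol to ketone; C3 carbinol and the C2–C3 bond (ring A, Nozaki–Hiyama–Kishi); C8–C9 (B-alkyl Suzuki, chain C3–C8 from (R)-β-citronellene); then C14–C15 and C11–C12 of ring C together, after re-attaching on C14 a carboxyl that ties C14 to O16 as an ester.
Forward: ring B from 2,4-dimethylphenol by oxidative dearomatisation (dienone ketal 4, dienol 5); ring C plus a temporary γ-lactone in one radical [3+2] event (step 9); lactone opened and its carbon removed by decarboxylation; chain joined at C9; ring A closed last.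
Enabling feature: ring C is a cyclopentane whose C12 bears an sp2 carbon (C2) and whose quaternary C15 carries C14 cis to O16, next to the C9=C10 double bond. This is the retron of a vinylcyclopropane (C12–C13–C14) adding across C15=C11 of a C15=C11–C10=C9 diene, with the C14 radical delivered from O16 by a two-atom tether.
Stereochemistry: C16 by catalytic asymmetric ketone reduction; C15 and C11 from C16 through the cis-fused rings of step 9; C12 by equilibration next to a ketone; C6 from the chiral pool; C3 by reagent-controlled reduction; C17 by hydroxyl-directed reduction from O16.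

Key step: step 9

Assumption: in the oxazaborolidine reduction of dienone 4 the quaternary ketal carbon C17 is taken to act as the larger carbonyl substituent, and the catalyst enantiomer is chosen to deliver the (R)-alcohol.

Step 1
Reactants: 1 2,4-dimethylphenol
Product: 2 2-bromo-4,6-dimethylphenol
Conditions: Br2, CH2Cl2, 0 °C
Reagents that add atoms: bromine, BrBr
Why: Electrophilic aromatic bromination goes to the only free position ortho to the hydroxyl (the future C17), the para and the other ortho position being blocked by methyl groups.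

Step 2
Reactants: 2 2-bromo-4,6-dimethylphenol
Product: 3 2-methoxy-4,6-dimethylphenol
Conditions: NaOMe, CuI (0.1 equiv), MeOH/DMF, 110 °C
Reagents that add atoms: sodium methoxide, [Na+].[O-]C
Why: Copper-catalysed Ullmann-type methoxylation of an ortho-bromophenol gives the guaiacol that carries both ring B oxygens and both ring methyl groups.

Step 3
Reactants: 3 2-methoxy-4,6-dimethylphenol
Product: 4 6,6-dimethoxy-2,4-dimethylcyclohexa-2,4-dien-1-one
Conditions: PhI(OAc)2, MeOH, 0 °C; solution used at once
Reagents that add atoms: methanol, CO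
Why: Hypervalent-iodine oxidative dearomatisation of a 2-methoxyphenol traps methanol at the methoxy-bearing carbon to give the o-quinone monoketal, and the methyl groups on C15 and C10 slow its Diels–Alder dimerisation.

Step 4
Reactants: 4 6,6-dimethoxy-2,4-dimethylcyclohexa-2,4-dien-1-one
Product: 5 (1R)-6,6-dimethoxy-2,4-dimethylcyclohexa-2,4-dien-1-ol
Conditions: the appropriate enantiomer of 2-methyl-CBS-oxazaborolidine (0.2 equiv), catecholborane, PhMe, −78 °C
Reagents that add atoms: none
Why: Corey–Bakshi–Shibata reduction delivers hydride 1,2 within the catalyst–borane–ketone complex and sets C16 (R, see assumption), while catecholborane at −78 °C leaves the diene untouched.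

Step 5
Reactants: 6 but-3-en-2-one; 7 (2-ethoxy-2-oxoethyl)dimethylsulfonium bromide
Product: 9 ethyl trans-2-acetylcyclopropane-1-carboxylate (racemic), via sulfonium ylide 8 (not isolated)
Conditions: K2CO3, CH2Cl2, rt
Reagents that add atoms: none
Why: The ester-stabilised sulfonium ylide adds to the enone and the enolate displaces dimethyl sulfide (Corey–Chaykovsky-type cyclopropanation) to give the trans isomer; racemic material suffices because both cyclopropane centres lose their configuration in step 9.

Step 6
Reactants: 9 ethyl trans-2-acetylcyclopropane-1-carboxylate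
Product: 10 trans-2-acetylcyclopropane-1-carboxylic acid (racemic)
Conditions: LiOH·H2O, THF/H2O, 0 °C → rt; then 1 M HCl
Reagents that add atoms: lithium hydroxide, [Li+].[OH-]
Why: Ester saponification, with the stable trans arrangement retained.

Step 7
Reactants: 5 (1R)-6,6-dimethoxy-2,4-dimethylcyclohexa-2,4-dien-1-ol; 10 trans-2-acetylcyclopropane-1-carboxylic acid
Product: 11 (1R)-6,6-dimethoxy-2,4-dimethylcyclohexa-2,4-dien-1-yl trans-2-acetylcyclopropane-1-carboxylate (both cyclopropane diastereomers)
Conditions: DCC, DMAP (0.1 equiv), CH2Cl2, 0 °C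
Reagents that add atoms: none
Why: Steglich esterification under buffered conditions spares the acid-sensitive dienol, and the two diastereomers that arise from the racemic acid converge in step 9.

Step 8
Reactants: 11 dienyl trans-2-acetylcyclopropane-1-carboxylate
Product: 12 (1R)-6,6-dimethoxy-2,4-dimethylcyclohexa-2,4-dien-1-yl trans-2-[1-(tert-butyldimethylsilyloxy)ethenyl]cyclopropane-1-carboxylate
Conditions: KHMDS, THF, −78 °C; TBSCl
Reagents that add atoms: tert-butyldimethylsilyl chloride, CC(C)(C)[Si](C)(C)Cl
Why: Kinetic enolate formation at the methyl group (the cyclopropyl α-hydrogens are not removed and the trans ring cannot undergo Dieckmann closure) and O-silylation give the 2-silyloxy-1-alkene, which is the vinylcyclopropane needed for step 9.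

Step 9
Reactants: 12 dienyl trans-2-[1-(tert-butyldimethylsilyloxy)ethenyl]cyclopropane-1-carboxylate
Product: 13 tricyclic γ-lactone (ring B 17,17-dimethoxy-9-ene, ring C with 12-[1-(tert-butyldimethylsilyloxy)ethenyl], C14 carboxyl lactonised onto O16)
Conditions: PhSSPh (0.2 equiv), AIBN (0.1 equiv), PhH (0.005 M), 80 °C
Reagents that add atoms: none
Why: Proposed new method: PhS• adds to the CH2 terminus (C1) of the silyl enol ether, the cyclopropylcarbinyl radical at C2 opens the C12–C14 bond towards the ester-stabilised C14 radical, C14 closes 5-exo-trig through the ester tether onto C15 of the ring diene (temporary γ-lactone), the allyl radical so formed (C11–C10–C9) closes 5-exo-trig from C11 onto C12 of the enol ether (ring C), and β-scission returns PhS• and the silyl enol ether, so the step is a chain isomerisation without reductant. The closest known reactions are the thiyl-radical-catalysed [3+2] cycloaddition of 2-vinylcyclopropane-1-carboxylates with alkenes, so far intermolecular, and the atom-transfer lactonisation of allyl α-halo esters, which shows that the slow s-cis ester rotamer can cyclise when radical generation is reversible, as ring opening is here. Attack is needed at the methyl-bearing diene terminus C15 and not at the unsubstituted terminus C9 that an untethered radical would choose; the two-atom tether allows only the 5-exo mode at C15, and closure of the allyl radical at C11 (five-membered ring) is preferred to closure at C9 (seven-membered ring). C15 and C11 are set from C16, because the lactone can only be cis-fused, which places C14 cis to O16, and ring C can only be cis-fused to ring B, which places C12 cis to C14. The temporary centre C14 must form with C13 syn to C11 (1,5-cis preference of the chair-like transition state), since the anti isomer cannot close ring C, while C12 may form as a mixture and is equilibrated in step 10. High dilution suppresses intermolecular addition, and both cyclopropane diastereomers of 12 converge because C12 and C14 lose their configuration on ring opening.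

Step 10
Reactants: 13 tricyclic γ-lactone
Product: 16 12-acetyl-16-O-TBS-17,17-dimethoxy ring B/C acid (C14 carboxylic acid), via lithium hydroxy-carboxylate 14 (not isolated), via bis-silyl derivative 15 (not isolated)
Conditions: LiOH·H2O, THF/MeOH/H2O, 50 °C; evaporate, PhMe azeotrope; TBSOTf, 2,6-lutidine, CH2Cl2, −78 → 0 °C; then K2CO3 (cat.), MeOH/H2O, pH 5 work-up
Reagents that add atoms: lithium hydroxide, [Li+].[OH-]; tert-butyldimethylsilyl trifluoromethanesulfonate, CC(C)(C)[Si](C)(C)OS(=O)(=O)C(F)(F)F
Why: Hydroxide opens the lactone, cleaves the silyl enol ether and equilibrates C12 next to the methyl ketone to the more stable epimer with the acetyl group trans to C10 and to the C14 carboxylate; silylation of the hindered C16 hydroxyl then blocks re-lactonisation and methanolysis frees the acid from its silyl ester (ester hydrolysis, thermodynamic epimerisation, silyl ether formation).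

Step 11
Reactants: 16 C14 carboxylic acid
Product: 18 12-acetyl-16-O-TBS-17,17-dimethoxy ring B/C ketone (C14 = CH2), via thiohydroxamate ester 17 (not isolated)
Conditions: N-hydroxypyridine-2-thione, DCC, DMAP (cat.), CH2Cl2, 0 °C, dark; then t-BuSH, hν (tungsten lamp), PhH, rt
Reagents that add atoms: none
Why: Barton reductive decarboxylation: the thiohydroxamate ester fragments under light to the secondary C14 radical, which takes hydrogen from the thiol, so the tether carbon leaves as CO2 and C14 becomes the CH2 of the target.

Step 12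
Reactants: 18 12-acetyl ketone
Product: 19 enol triflate (12-[1-(trifluoromethanesulfonyloxy)ethenyl])
Conditions: KHMDS, THF, −78 °C; PhNTf2, −78 → 0 °C
Reagents that add atoms: N-phenylbis(trifluoromethanesulfonimide), O=S(=O)(N(c1ccccc1)S(=O)(=O)C(F)(F)F)C(F)(F)F
Why: Kinetic deprotonation at the methyl group and O-triflation give the 2-triflyloxy-1-alkene made of C2 and C1 (enol triflate formation), and the hindered C12 methine keeps its configuration at −78 °C.

Step 13
Reactants: 19 enol triflate ketal
Product: 20 ring B enone (C17 ketone conjugated with C9=C10)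
Conditions: PPTS, acetone/H2O, 40 °C
Reagents that add atoms: water, O
Why: Acid hydrolysis of the allylic dimethyl ketal unveils the C17 ketone, and the silyl ether and enol triflate tolerate the weak acid.

Step 14
Reactants: 20 ring B enone
Product: 21 9-iodo enone
Conditions: I2, pyridine, CH2Cl2, rt
Reagents that add atoms: iodine, II
Why: α-Iodination of the enone by conjugate addition of pyridine, iodination of the enolate and elimination puts iodine on C9, the only vinylic C–H α to the ketone.

Step 15
Reactants: 22 (3R)-3,7-dimethylocta-1,6-diene ((R)-β-citronellene)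
Product: 24 (3R)-6,6-dimethoxy-3-methylhex-1-ene, via (4R)-4-methylhex-5-enal 23 (not isolated)
Conditions: O3 (1 equiv), CH2Cl2/MeOH, −78 °C; TsOH·H2O (cat.); Me2S, −78 °C → rt; NaHCO3
Reagents that add atoms: methanol, CO
Why: Ozone attacks the electron-rich trisubstituted alkene much faster than the monosubstituted one and acidic methanol converts the aldehyde into its dimethyl acetal (chemoselective ozonolysis, acetalisation); the C6 stereocentre comes unchanged from the chiral pool.

Step 16
Reactants: 24 (3R)-6,6-dimethoxy-3-methylhex-1-ene; 21 9-iodo enone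
Product: 26 9-alkyl enone (chain C8–C3 on C9, C3 as dimethyl acetal), via B-alkyl-9-BBN adduct 25 (not isolated)
Conditions: 9-BBN, THF, 0 °C → rt; then 21, PdCl2(dppf) (0.1 equiv), AsPh3, K3PO4 (aq.), DMF/THF, rt
Reagents that add atoms: none
Why: Anti-Markovnikov hydroboration puts boron on C8 and B-alkyl Suzuki–Miyaura coupling joins C8 to C9; zerovalent palladium inserts into the C–I bond of the α-iodoenone at room temperature far faster than into the enol triflate.

Step 17
Reactants: 26 9-alkyl enone acetal
Product: 27 C3 aldehyde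
Conditions: PPTS, acetone/H2O, 50 °C
Reagents that add atoms: water, O
Why: Mild acid hydrolysis of the dimethyl acetal frees the C3 aldehyde for ring closure.

Step 18
Reactants: 27 C3 aldehyde enol triflate
Product: 28 tricyclic allylic alcohols (ring A closed, C3 epimers)
Conditions: CrCl2 (10 equiv), NiCl2 (0.02 equiv), DMSO (0.002 M), rt, syringe-pump addition of 27
Reagents that add atoms: none
Why: Nozaki–Hiyama–Kishi reaction: nickel-catalysed formation of the C2 alkenylchromium species from the enol triflate and its addition to the C3 aldehyde close the 11-membered ring A under high dilution and install the 2-methylene-3-ol unit, while the hindered ring B ketone is not attacked; the C3 configuration is not relied on.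

Step 19
Reactants: 28 allylic alcohols
Product: 29 C3 ketone (1-en-3-one)
Conditions: Dess–Martin periodinane, NaHCO3, CH2Cl2, 0 °C
Reagents that add atoms: none
Why: Dess–Martin oxidation merges both C3 epimers into one α-methylene ketone.

Step 20
Reactants: 29 C3 ketone
Product: 30 (3R)-allylic alcohol
Conditions: (S)-2-methyl-CBS-oxazaborolidine (1 equiv), catecholborane (1.2 equiv), PhMe, −78 °C
Reagents that add atoms: none
Why: Corey–Bakshi–Shibata reduction with the α-branched alkenyl arm (C2) as the large group should give the (3R)-alcohol by reagent control; the ring B ketone, a tetrasubstituted enone next to the silyloxy-bearing C16, is left alone with one equivalent of borane.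

Step 21
Reactants: 30 (3R)-allylic alcohol
Product: 31 (3R)-acetate
Conditions: Ac2O, pyridine, DMAP (cat.), CH2Cl2, 0 °C
Reagents that add atoms: acetic anhydride, CC(=O)OC(C)=O
Why: DMAP-catalysed acylation of the only free hydroxyl gives the C3 acetate.

Step 22
Reactants: 31 (3R)-acetate silyl ether
Product: 32 16-hydroxy-17-ketone
Conditions: HF·pyridine, pyridine/THF, 0 °C → rt
Reagents that add atoms: none
Why: Fluoride cleaves the silyl ether under buffered, non-basic conditions that spare the acetate and do not enolise the α-hydroxy ketone.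

Step 23
Reactants: 32 16-hydroxy-17-ketone
Product: 33 CNP0192310.2
Conditions: Me4NBH(OAc)3, MeCN/AcOH, −30 °C
Reagents that add atoms: none
Why: Hydroxyl-directed (Saksena–Evans) reduction: the C16 hydroxyl exchanges onto boron and hydride is delivered within the complex to the face of the C17 ketone that carries O16, so the new hydroxyl ends trans to O16 (17R), and the acetate and alkenes are inert.

Compound list
1 | 2,4-dimethylphenol | Cc1ccc(O)c(C)c1 | starting material
2 | 2-bromo-4,6-dimethylphenol | Cc1cc(C)c(O)c(Br)c1 | intermediate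
3 | 2-methoxy-4,6-dimethylphenol | COc1cc(C)cc(C)c1O | intermediate
4 | 6,6-dimethoxy-2,4-dimethylcyclohexa-2,4-dien-1-one (ring B; C16 ketone, C17 ketal) | COC1(OC)C=C(C)C=C(C)C1=O | intermediate
5 | (1R)-6,6-dimethoxy-2,4-dimethylcyclohexa-2,4-dien-1-ol (16R) | COC1(OC)C=C(C)C=C(C)[C@H]1O | intermediate
6 | but-3-en-2-one | CC(=O)C=C | starting material
7 | (2-ethoxy-2-oxoethyl)dimethylsulfonium bromide | CCOC(=O)C[S+](C)C.[Br-] | starting material
8 | ethyl 2-(dimethylsulfonio)acetate ylide | CCOC(=O)[CH-][S+](C)C | intermediate
9 | ethyl trans-2-acetylcyclopropane-1-carboxylate, racemic (1R,2R enantiomer drawn) | CC(=O)[C@@H]1C[C@H]1C(=O)OCC | intermediate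
10 | trans-2-acetylcyclopropane-1-carboxylic acid, racemic (1R,2R enantiomer drawn) | CC(=O)[C@@H]1C[C@H]1C(O)=O | intermediate
11 | (1R)-6,6-dimethoxy-2,4-dimethylcyclohexa-2,4-dien-1-yl trans-2-acetylcyclopropane-1-carboxylate (one of the two cyclopropane diastereomers drawn, both used) | CC(=O)[C@@H]1C[C@H]1C(=O)O[C@@H]2C(C)=CC(C)=CC2(OC)OC | intermediate
12 | (1R)-6,6-dimethoxy-2,4-dimethylcyclohexa-2,4-dien-1-yl trans-2-[1-(tert-butyldimethylsilyloxy)ethenyl]cyclopropane-1-carboxylate (one diastereomer drawn, both used) | C=C(O[Si](C)(C)C(C)(C)C)[C@@H]1C[C@H]1C(=O)O[C@@H]2C(C)=CC(C)=CC2(OC)OC | intermediate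
13 | tricyclic γ-lactone: ring B 17,17-dimethoxy-9-ene, ring C cis-fused, C14 carboxyl lactonised onto O16; O16, C14 and C12 on one face of ring B, H11 and the C15 methyl on the other; H14 and the C12 silyloxyethenyl group cis to the C15 methyl (C12 epimer may accompany it) | COC1(OC)C=C(C)[C@H]2[C@H](C(=C)O[Si](C)(C)C(C)(C)C)C[C@H]3C(=O)O[C@@H]1[C@@]23C | intermediate
14 | lithium carboxylate of the ring-opened 16-hydroxy 12-acetyl acid | [Li+].COC1(OC)C=C(C)[C@H]2[C@H](C(C)=O)C[C@@H](C([O-])=O)[C@@]2(C)[C@H]1O | intermediate
15 | 16-O-TBS ether TBS ester of the 12-acetyl acid | COC1(OC)C=C(C)[C@H]2[C@H](C(C)=O)C[C@@H](C(=O)O[Si](C)(C)C(C)(C)C)[C@@]2(C)[C@H]1O[Si](C)(C)C(C)(C)C | intermediate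
16 | 12-acetyl-16-O-TBS-17,17-dimethoxy ring B/C C14 carboxylic acid (acetyl trans to C10 and to the carboxyl) | COC1(OC)C=C(C)[C@H]2[C@H](C(C)=O)C[C@@H](C(O)=O)[C@@]2(C)[C@H]1O[Si](C)(C)C(C)(C)C | intermediate
17 | N-acyloxypyridine-2-thione (thiohydroxamate) ester of 16 | COC1(OC)C=C(C)[C@H]2[C@H](C(C)=O)C[C@@H](C(=O)ON3C=CC=CC3=S)[C@@]2(C)[C@H]1O[Si](C)(C)C(C)(C)C | intermediate
18 | 12-acetyl-16-O-TBS-17,17-dimethoxy cis-fused ring B/C ketone (C14 = CH2) | COC1(OC)C=C(C)[C@H]2[C@H](C(C)=O)CC[C@@]2(C)[C@H]1O[Si](C)(C)C(C)(C)C | intermediate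
19 | enol triflate of 18 (12-[1-(trifluoromethanesulfonyloxy)ethenyl]) | COC1(OC)C=C(C)[C@H]2[C@H](C(=C)OS(=O)(=O)C(F)(F)F)CC[C@@]2(C)[C@H]1O[Si](C)(C)C(C)(C)C | intermediate
20 | ring B enone (C17 ketone, C9=C10), 16-O-TBS, 12-enol triflate | O=C1C=C(C)[C@H]2[C@H](C(=C)OS(=O)(=O)C(F)(F)F)CC[C@@]2(C)[C@H]1O[Si](C)(C)C(C)(C)C | intermediate
21 | 9-iodo enone | O=C1C(I)=C(C)[C@H]2[C@H](C(=C)OS(=O)(=O)C(F)(F)F)CC[C@@]2(C)[C@H]1O[Si](C)(C)C(C)(C)C | intermediate
22 | (3R)-3,7-dimethylocta-1,6-diene ((R)-β-citronellene) | CC(C)=CCC[C@@H](C)C=C | starting material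
23 | (4R)-4-methylhex-5-enal | O=CCC[C@@H](C)C=C | intermediate
24 | (3R)-6,6-dimethoxy-3-methylhex-1-ene | COC(OC)CC[C@@H](C)C=C | intermediate
25 | B-alkyl-9-BBN adduct of 24 (boron on C8) | COC(OC)CC[C@@H](C)CCB1C2CCCC1CCC2 | intermediate
26 | 9-alkyl enone: chain C8–C3 on C9, C3 as dimethyl acetal, 16-O-TBS, 12-enol triflate | COC(OC)CC[C@@H](C)CCC1=C(C)[C@H]2[C@H](C(=C)OS(=O)(=O)C(F)(F)F)CC[C@@]2(C)[C@@H](O[Si](C)(C)C(C)(C)C)C1=O | intermediate
27 | C3 aldehyde of 26 | O=CCC[C@@H](C)CCC1=C(C)[C@H]2[C@H](C(=C)OS(=O)(=O)C(F)(F)F)CC[C@@]2(C)[C@@H](O[Si](C)(C)C(C)(C)C)C1=O | intermediate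
28 | tricyclic 2-methylene-3-ols (ring A closed, C3 epimers), 16-O-TBS, 17-ketone | C=C1C(O)CC[C@@H](C)CCC2=C(C)[C@H]3[C@H]1CC[C@@]3(C)[C@@H](O[Si](C)(C)C(C)(C)C)C2=O | intermediate
29 | tricyclic 2-methylene-3-ketone, 16-O-TBS, 17-ketone | C=C1C(=O)CC[C@@H](C)CCC2=C(C)[C@H]3[C@H]1CC[C@@]3(C)[C@@H](O[Si](C)(C)C(C)(C)C)C2=O | intermediate
30 | (3R)-allylic alcohol, 16-O-TBS, 17-ketone | C=C1[C@H](O)CC[C@@H](C)CCC2=C(C)[C@H]3[C@H]1CC[C@@]3(C)[C@@H](O[Si](C)(C)C(C)(C)C)C2=O | intermediate
31 | (3R)-acetate, 16-O-TBS, 17-ketone | C=C1[C@H](OC(C)=O)CC[C@@H](C)CCC2=C(C)[C@H]3[C@H]1CC[C@@]3(C)[C@@H](O[Si](C)(C)C(C)(C)C)C2=O | intermediate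
32 | (3R)-acetate, 16-hydroxy-17-ketone | C=C1[C@H](OC(C)=O)CC[C@@H](C)CCC2=C(C)[C@H]3[C@H]1CC[C@@]3(C)[C@@H](O)C2=O | intermediate
33 | CNP0192310.2: (3R,6S,11R,12R,15R,16R,17R)-3-acetoxy-16,17-diol in the numbering above | C=C1[C@H](OC(C)=O)CC[C@@H](C)CCC2=C(C)[C@H]3[C@H]1CC[C@@]3(C)[C@@H](O)[C@@H]2O | target

Total steps: 23. Longest linear sequence: 20 steps (1–4, 7–14, 16–23).

Steps most likely to fail

1. Step 9. The 5-exo closure of the ester-tethered C14 radical may be too slow (unfavourable s-trans ester rotamer), so that the open-chain radical is diverted into oligomers or thiol adducts, or the first closure may occur with C13 anti to C11, which blocks the second ring closure. Fallback with known chemistry, from 5 back to 16: alcohol 5 is converted with glyoxylic acid chloride p-toluenesulfonylhydrazone (PhNMe2, then Et3N) into the diazoacetate F1. Rh2(OAc)4 closes it by intramolecular cyclopropanation of C15=C11 to the vinylcyclopropane lactone F2, which fixes C14–C15 cis to O16. The established intermolecular thiyl-radical [3+2] cycloaddition of this 2-vinylcyclopropane-1-carboxylate with but-3-en-2-ol (PhSSPh, AIBN, PhH, 80 °C) inserts C13–C12 between C14 and C11 and gives the hydroxyethyl lactone F3. Dess–Martin oxidation gives the acetyl lactone F4, which is taken through step 10 to 16.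

2. Step 4. The dienone may dimerise before it is reduced, and the catalyst may discriminate poorly between the two hindered flanks of the ketone, which would erode the enantiomeric purity on which every later centre depends. Fallback, from 4 back to 5: NaBH4/CeCl3 (MeOH, −78 °C, directly on the solution from step 3) gives the racemic dienol F5. Acylative kinetic resolution with benzotetramisole of the appropriate hand, isobutyric anhydride and iPr2NEt should then convert the (S)-alcohol into the isobutyrate F6 and leave (R)-alcohol 5.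

3. Step 18. Closure of the strained 11-membered ring may lose to oligomerisation or to reduction of the triflate without C–C bond formation. Fallback that closes ring A at C8–C9 instead, from 19 and 23 back to 30: enol triflate 19 and aldehyde 23 (isolated by leaving out the acid in step 15) are joined by an intermolecular Nozaki–Hiyama–Kishi reaction to the allylic alcohols F7. Dess–Martin oxidation gives the enone F8 and reduction as in step 20 gives the (3R)-alcohol F9. Ketal hydrolysis gives the ring B enone F10 and iodination the iodoenone F11. Chemoselective hydroboration of the monosubstituted C7=C8 alkene (9-BBN, or the more discriminating dicyclohexylborane) gives the borane F12, and intramolecular B-alkyl Suzuki coupling under high dilution (PdCl2(dppf), AsPh3, K3PO4) gives 30.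

Further compounds
F1 | step 9 | (1R)-6,6-dimethoxy-2,4-dimethylcyclohexa-2,4-dien-1-yl diazoacetate | [N-]=[N+]=CC(=O)O[C@@H]1C(C)=CC(C)=CC1(OC)OC
F2 | step 9 | vinylcyclopropane lactone (cyclopropane C11–C14–C15 on ring B, C14 carboxyl lactonised onto O16) | COC1(OC)C=C(C)[C@H]2[C@H]3C(=O)O[C@@H]1[C@@]23C
F3 | step 9 | tricyclic lactone with 12-(1-hydroxyethyl) group (carbinol epimers) | COC1(OC)C=C(C)[C@H]2[C@H](C(C)O)C[C@H]3C(=O)O[C@@H]1[C@@]23C
F4 | step 9 | tricyclic lactone with 12-acetyl group | COC1(OC)C=C(C)[C@H]2[C@H](C(C)=O)C[C@H]3C(=O)O[C@@H]1[C@@]23C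
F5 | step 4 | racemic 6,6-dimethoxy-2,4-dimethylcyclohexa-2,4-dien-1-ol | COC1(OC)C=C(C)C=C(C)C1O
F6 | step 4 | (1S)-6,6-dimethoxy-2,4-dimethylcyclohexa-2,4-dien-1-yl 2-methylpropanoate | COC1(OC)C=C(C)C=C(C)[C@@H]1OC(=O)C(C)C
F7 | step 18 | open-chain 2-methylene-3-ols (C3 epimers) from 19 and 23, ring B ketal | COC1(OC)C=C(C)[C@H]2[C@H](C(=C)C(O)CC[C@@H](C)C=C)CC[C@@]2(C)[C@H]1O[Si](C)(C)C(C)(C)C
F8 | step 18 | open-chain 2-methylene-3-ketone, ring B ketal | COC1(OC)C=C(C)[C@H]2[C@H](C(=C)C(=O)CC[C@@H](C)C=C)CC[C@@]2(C)[C@H]1O[Si](C)(C)C(C)(C)C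
F9 | step 18 | open-chain (3R)-allylic alcohol, ring B ketal | COC1(OC)C=C(C)[C@H]2[C@H](C(=C)[C@H](O)CC[C@@H](C)C=C)CC[C@@]2(C)[C@H]1O[Si](C)(C)C(C)(C)C
F10 | step 18 | open-chain (3R)-allylic alcohol, ring B enone | O=C1C=C(C)[C@H]2[C@H](C(=C)[C@H](O)CC[C@@H](C)C=C)CC[C@@]2(C)[C@H]1O[Si](C)(C)C(C)(C)C
F11 | step 18 | open-chain (3R)-allylic alcohol, ring B 9-iodo enone | O=C1C(I)=C(C)[C@H]2[C@H](C(=C)[C@H](O)CC[C@@H](C)C=C)CC[C@@]2(C)[C@H]1O[Si](C)(C)C(C)(C)C
F12 | step 18 | B-alkyl-9-BBN adduct of F11 (boron on C8) | O=C1C(I)=C(C)[C@H]2[C@H](C(=C)[C@H](O)CC[C@@H](C)CCB3C4CCCC3CCC4)CC[C@@]2(C)[C@H]1O[Si](C)(C)C(C)(C)C
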